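A direct plan would build syringaldehyde A2 from p-cresol A1 by exhaustive bromination and copper-catalysed methoxylation,
O-alkylate A2 with a 2-halopropanoic acid, extend the aldehyde to the cinnamate acid A3, join A3 to
3,4,5-trimethoxybenzaldehyde A4 by a photoredox/chromium decarboxylative addition to give the threo ester A5, and reduce A5.
Its weakest steps would be: (a) the bromination/methoxylation sequence to A2, harsh steps spent on a catalogue aldehyde;
(b) the decarboxylative radical addition, which would have to make C7–C8 and both stereocentres at once by capture of a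
1-(aryloxy)alkyl radical without precedent, the threo outcome resting on an assumed chelate and the cinnamate of A3 open to radical attack;
(c) the closing i-Bu2AlH reduction of the cinnamate, excess hydride on the most valuable, unprotected material.

Plan of the new route
The retrosynthesis cuts, in order: C1'–C7' (ring B to the intact (E)-3-hydroxypropenyl unit, Suzuki coupling); the C8–H and C9–H bonds, so that C8–C9 becomes a C8=C9 methylene; C7–H (ketone reduction, then resolution); C8=C9 (C9 from formaldehyde); and the O4'–C8 ether, made by SN2 at an achiral primary carbon.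
Feature used: C8 carries one H and the C9 methyl next to the C7 hydroxyl, so the C7–C8–C9 array is the hydrogenation product of a 2-aryloxy allylic alcohol whose hydroxyl can steer rhodium to one face of C8.
No ring is formed; rings A and B are bought ready-made, so no steps go into a commodity aldehyde.
C7 and C8 are set in two separate closed-shell steps (resolution, then 1,2-relay from C7 to C8), not by one radical addition.
The allylic alcohol arrives whole in the last step under mild base, so no hydride reagent meets late material.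
Key step: step 5

Remark: the target is the threo (7R,8R) isomer of the SMILES; C7 is the carbinol carbon, C8 the ether carbon, C9 the methyl carbon, primed locants belong to ring B and its propenyl chain; 1, 2 and 9 are taken as catalogue compounds.

Step 1
Reactants: 1 2-bromo-1-(3,4,5-trimethoxyphenyl)ethan-1-one; 2 4-bromo-2,6-dimethoxyphenol
Product: 3 2-(4-bromo-2,6-dimethoxyphenoxy)-1-(3,4,5-trimethoxyphenyl)ethan-1-one
Conditions: K2CO3 (1.5 equiv), acetone, 56 °C
Reagents that add atoms: none
Why: Williamson ether synthesis: the phenoxide of 2 displaces the primary α-keto bromide of 1 by SN2, so the hindered O4'–C8 bond is formed while C8 is still an unhindered, achiral CH2; no stereocentre is formed.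

Step 2
Reactants: 3 2-(4-bromo-2,6-dimethoxyphenoxy)-1-(3,4,5-trimethoxyphenyl)ethan-1-one
Product: 5 2-(4-bromo-2,6-dimethoxyphenoxy)-1-(3,4,5-trimethoxyphenyl)prop-2-en-1-one, via Mannich base 4 (not isolated)
Conditions: (CH2O)n (3 equiv), i-Pr2NH2(+) CF3CO2(−) (1 equiv), CF3CO2H (10 mol%), THF, 66 °C
Reagents that add atoms: paraformaldehyde (as formaldehyde), C=O
Why: Mannich α-methylenation: the iminium ion from formaldehyde and diisopropylammonium is attacked by the enol of 3 at C8, its only enolisable carbon, and the hindered amine is then lost from 4 by E1cB elimination to give the C8=C9 methylene, after which no α-hydrogen remains for a second reaction; no stereocentre is formed.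

Step 3
Reactants: 5 2-(4-bromo-2,6-dimethoxyphenoxy)-1-(3,4,5-trimethoxyphenyl)prop-2-en-1-one
Product: 6 racemic 2-(4-bromo-2,6-dimethoxyphenoxy)-1-(3,4,5-trimethoxyphenyl)prop-2-en-1-ol
Conditions: NaBH4 (1.1 equiv), CeCl3·7H2O (1.1 equiv), MeOH/CH2Cl2, −20 °C; then aq. NaHCO3
Reagents that add atoms: none
Why: Luche reduction: CeCl3 activates the carbonyl and the hard methoxyborohydrides add 1,2 and not 1,4, giving the allylic alcohol as a racemate at C7, which is resolved in the next step.

Step 4
Reactants: 6 racemic 2-(4-bromo-2,6-dimethoxyphenoxy)-1-(3,4,5-trimethoxyphenyl)prop-2-en-1-ol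
Product: 7 (R)-2-(4-bromo-2,6-dimethoxyphenoxy)-1-(3,4,5-trimethoxyphenyl)prop-2-en-1-ol
Conditions: Ti(O-i-Pr)4 (20 mol%), L-(+)-diisopropyl tartrate (30 mol%), t-BuOOH (0.6 equiv), 4 Å molecular sieves, CH2Cl2, −20 °C; then aq. NaOH/NaCl
Reagents that add atoms: none
Why: Sharpless kinetic resolution: in the complex formed from Ti(O-i-Pr)4 and the tartrate the (S)-enantiomer of 6 is epoxidised fast at its electron-rich C8=C9 enol ether bond while the (R)-enantiomer reacts slowly and is recovered as 7 (at most half of 6), the sense following the rule for secondary allylic alcohols in which the alkene carbon outranks the other carbinol substituent, so that L-(+)-tartrate leaves the (R)-alcohol and C7 is fixed as R.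

Step 5
Reactants: 7 (R)-2-(4-bromo-2,6-dimethoxyphenoxy)-1-(3,4,5-trimethoxyphenyl)prop-2-en-1-ol
Product: 8 (1R,2R)-2-(4-bromo-2,6-dimethoxyphenoxy)-1-(3,4,5-trimethoxyphenyl)propan-1-ol
Conditions: [Rh(nbd)(dppb)]BF4 (5 mol%; nbd = norbornadiene, dppb = 1,4-bis(diphenylphosphino)butane), H2 (50 bar), CH2Cl2, 25 °C
Reagents that add atoms: none
Why: Hydroxyl-directed homogeneous hydrogenation: after loss of norbornadiene the cationic monovalent rhodium binds the C7 hydroxyl and the C8=C9 enol ether alkene of 7 together, adds H2 oxidatively and transfers both hydrogens to the alkene face that carries the bound oxygen. The closest known reaction type is the directed hydrogenation of 2-substituted secondary allylic alcohols with this catalyst, the model that turns 2-(hydroxyalkyl)acrylates into anti 3-hydroxy-2-methyl esters. No ring is closed. The new C8 stereocentre is controlled by C7 through allylic 1,2-strain: in the chelate ring A must turn toward the unsubstituted C9 methylene and away from the 2,6-dimethoxyaryloxy group on C8, so that (7R) is relayed to (8R), the threo pair, while C9 becomes the methyl group. The step needs facial selectivity and chemoselectivity: the first is secured by the size of the C8 aryloxy group and by high hydrogen pressure, which should outrun rhodium-mediated isomerisation of the allylic alcohol to the saturated ketone, the second by the order of steps, since the aryl bromide is inert to the catalyst and the propenyl alkene of ring B is not yet in the molecule.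

Step 6
Reactants: 8 (1R,2R)-2-(4-bromo-2,6-dimethoxyphenoxy)-1-(3,4,5-trimethoxyphenyl)propan-1-ol; 9 (E)-3-(4,4,5,5-tetramethyl-1,3,2-dioxaborolan-2-yl)prop-2-en-1-ol
Product: 10 (1R,2R)-2-{4-[(E)-3-hydroxyprop-1-enyl]-2,6-dimethoxyphenoxy}-1-(3,4,5-trimethoxyphenyl)propan-1-ol (target)
Conditions: Pd(dppf)Cl2 (5 mol%; dppf = 1,1'-bis(diphenylphosphino)ferrocene), K3PO4 (3 equiv), 1,4-dioxane/H2O (5:1), 80 °C
Reagents that add atoms: none
Why: Suzuki–Miyaura coupling: zerovalent palladium inserts into the aryl C–Br bond of ring B, the alkenyl group of 9 is transferred from boron with retention of the (E) geometry and reductive elimination forms C1'–C7'; both free hydroxyls tolerate the mild base and C7 and C8 are not touched.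

Compound list
1 | 2-bromo-1-(3,4,5-trimethoxyphenyl)ethan-1-one | COc1cc(C(=O)CBr)cc(OC)c1OC | starting material
2 | 4-bromo-2,6-dimethoxyphenol | COc1cc(Br)cc(OC)c1O | starting material
3 | 2-(4-bromo-2,6-dimethoxyphenoxy)-1-(3,4,5-trimethoxyphenyl)ethan-1-one | COc1cc(C(=O)COc2c(OC)cc(Br)cc2OC)cc(OC)c1OC | intermediate
4 | 2-(4-bromo-2,6-dimethoxyphenoxy)-3-(diisopropylamino)-1-(3,4,5-trimethoxyphenyl)propan-1-one (Mannich base, racemic) | COc1cc(C(=O)C(CN(C(C)C)C(C)C)Oc2c(OC)cc(Br)cc2OC)cc(OC)c1OC | intermediate
5 | 2-(4-bromo-2,6-dimethoxyphenoxy)-1-(3,4,5-trimethoxyphenyl)prop-2-en-1-one | COc1cc(C(=O)C(=C)Oc2c(OC)cc(Br)cc2OC)cc(OC)c1OC | intermediate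
6 | racemic 2-(4-bromo-2,6-dimethoxyphenoxy)-1-(3,4,5-trimethoxyphenyl)prop-2-en-1-ol | COc1cc(C(O)C(=C)Oc2c(OC)cc(Br)cc2OC)cc(OC)c1OC | intermediate
7 | (R)-2-(4-bromo-2,6-dimethoxyphenoxy)-1-(3,4,5-trimethoxyphenyl)prop-2-en-1-ol | COc1cc([C@@H](O)C(=C)Oc2c(OC)cc(Br)cc2OC)cc(OC)c1OC | intermediate
8 | (1R,2R)-2-(4-bromo-2,6-dimethoxyphenoxy)-1-(3,4,5-trimethoxyphenyl)propan-1-ol | COc1cc([C@@H](O)[C@@H](C)Oc2c(OC)cc(Br)cc2OC)cc(OC)c1OC | intermediate
9 | (E)-3-(4,4,5,5-tetramethyl-1,3,2-dioxaborolan-2-yl)prop-2-en-1-ol | OC/C=C/B1OC(C)(C)C(C)(C)O1 | starting material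
10 | (1R,2R)-2-{4-[(E)-3-hydroxyprop-1-enyl]-2,6-dimethoxyphenoxy}-1-(3,4,5-trimethoxyphenyl)propan-1-ol | COc1cc([C@@H](O)[C@@H](C)Oc2c(OC)cc(/C=C/CO)cc2OC)cc(OC)c1OC | target

Total step count: 6. Longest linear sequence: 6 steps (1 and 2 to 10).

Steps most likely to fail

Step 5 (key step). The ether and methoxy oxygens of ring B could compete with the hydroxyl for rhodium, or the catalyst could isomerise the allylic alcohol to the saturated ketone; either process would erode the threo selectivity. The fallback sets out from phenol 2 and comes back at 8, setting C8 first from the chiral pool. Mitsunobu reaction of 2 with ethyl (S)-lactate (PPh3, DIAD, THF) would give, with inversion, ethyl (R)-2-(4-bromo-2,6-dimethoxyphenoxy)propanoate F1. MeNHOMe·HCl with i-PrMgCl would convert it into the Weinreb amide (R)-2-(4-bromo-2,6-dimethoxyphenoxy)-N-methoxy-N-methylpropanamide F2. Addition of 3,4,5-(MeO)3C6H2MgBr in THF would give the ketone (R)-2-(4-bromo-2,6-dimethoxyphenoxy)-1-(3,4,5-trimethoxyphenyl)propan-1-one F3. Felkin–Anh reduction with the non-chelating hydride KBH(s-Bu)3 at −78 °C should then give 8.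

Step 4. A small rate difference between the enantiomers, or titanium-induced breakdown of the enol ether, would leave 7 in low enantiomeric purity, and the resolution cannot return more than half of 6. The fallback sets out from ketone 3 and comes back at 7, replacing steps 2 to 4 by an enantioselective reduction of a ketone whose C8 is masked as an sp3 carbon. Aminomethylation of 3 with CH2=NMe2(+) I(−) would give the racemic Mannich base 2-(4-bromo-2,6-dimethoxyphenoxy)-3-(dimethylamino)-1-(3,4,5-trimethoxyphenyl)propan-1-one F4. Asymmetric transfer hydrogenation with RuCl[(S,S)-TsDPEN](p-cymene) (TsDPEN = N-tosyl-1,2-diphenylethane-1,2-diamine) in HCO2H/Et3N should give (1R)-2-(4-bromo-2,6-dimethoxyphenoxy)-3-(dimethylamino)-1-(3,4,5-trimethoxyphenyl)propan-1-ol F5 as both C2 epimers, which do not matter. Oxidation with mCPBA would give (1R)-2-(4-bromo-2,6-dimethoxyphenoxy)-3-(dimethylamino)-1-(3,4,5-trimethoxyphenyl)propan-1-ol N-oxide F6. Cope elimination on warming in THF, for which the only β-hydrogen is the one on C8, should then give 7.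

Step 2. The captodative enone 5 could oligomerise or take up the amine by conjugate addition under the hot, acidic conditions, and 3 could be aminomethylated twice. The fallback sets out from 3 and comes back at 5, releasing the enone cold and without acid. Aldol addition of 3 to aqueous formaldehyde with K2CO3 in ethanol would give the isolated 2-(4-bromo-2,6-dimethoxyphenoxy)-3-hydroxy-1-(3,4,5-trimethoxyphenyl)propan-1-one F7. Mesylation (MsCl, Et3N, CH2Cl2, 0 °C) would give 2-(4-bromo-2,6-dimethoxyphenoxy)-3-oxo-3-(3,4,5-trimethoxyphenyl)propyl methanesulfonate F8, and elimination with DBU at 0 °C should give 5.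

Further compounds
F1 | step 5 | ethyl (R)-2-(4-bromo-2,6-dimethoxyphenoxy)propanoate | C[C@@H](Oc1c(OC)cc(Br)cc1OC)C(=O)OCC
F2 | step 5 | (R)-2-(4-bromo-2,6-dimethoxyphenoxy)-N-methoxy-N-methylpropanamide | C[C@@H](Oc1c(OC)cc(Br)cc1OC)C(=O)N(C)OC
F3 | step 5 | (R)-2-(4-bromo-2,6-dimethoxyphenoxy)-1-(3,4,5-trimethoxyphenyl)propan-1-one | C[C@@H](Oc1c(OC)cc(Br)cc1OC)C(=O)c1cc(OC)c(OC)c(OC)c1
F4 | step 4 | 2-(4-bromo-2,6-dimethoxyphenoxy)-3-(dimethylamino)-1-(3,4,5-trimethoxyphenyl)propan-1-one (racemic) | COc1cc(C(=O)C(CN(C)C)Oc2c(OC)cc(Br)cc2OC)cc(OC)c1OC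
F5 | step 4 | (1R)-2-(4-bromo-2,6-dimethoxyphenoxy)-3-(dimethylamino)-1-(3,4,5-trimethoxyphenyl)propan-1-ol (both C2 epimers) | COc1cc([C@@H](O)C(CN(C)C)Oc2c(OC)cc(Br)cc2OC)cc(OC)c1OC
F6 | step 4 | (1R)-2-(4-bromo-2,6-dimethoxyphenoxy)-3-(dimethylamino)-1-(3,4,5-trimethoxyphenyl)propan-1-ol N-oxide | COc1cc([C@@H](O)C(C[N+](C)(C)[O-])Oc2c(OC)cc(Br)cc2OC)cc(OC)c1OC
F7 | step 2 | 2-(4-bromo-2,6-dimethoxyphenoxy)-3-hydroxy-1-(3,4,5-trimethoxyphenyl)propan-1-one (racemic) | COc1cc(C(=O)C(CO)Oc2c(OC)cc(Br)cc2OC)cc(OC)c1OC
F8 | step 2 | 2-(4-bromo-2,6-dimethoxyphenoxy)-3-oxo-3-(3,4,5-trimethoxyphenyl)propyl methanesulfonate (racemic) | COc1cc(C(=O)C(COS(C)(=O)=O)Oc2c(OC)cc(Br)cc2OC)cc(OC)c1OC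
A1 | direct plan | p-cresol | Cc1ccc(O)cc1
A2 | direct plan | syringaldehyde | COc1cc(C=O)cc(OC)c1O
A3 | direct plan | 2-{2,6-dimethoxy-4-[(E)-3-methoxy-3-oxoprop-1-enyl]phenoxy}propanoic acid (racemic) | CC(Oc1c(OC)cc(/C=C/C(=O)OC)cc1OC)C(=O)O
A4 | direct plan | 3,4,5-trimethoxybenzaldehyde | COc1cc(C=O)cc(OC)c1OC
A5 | direct plan | methyl (E)-3-(4-{[(1R,2R)-1-hydroxy-1-(3,4,5-trimethoxyphenyl)propan-2-yl]oxy}-3,5-dimethoxyphenyl)prop-2-enoate | COc1cc([C@@H](O)[C@@H](C)Oc2c(OC)cc(/C=C/C(=O)OC)cc2OC)cc(OC)c1OC
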